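The target, a cis-fused (5R,8S,10S) drimane-type decalin carrying an E-configured C9=C11 arylmethylidene, is disconnected at C8–C9 of ring B. The key step exploits the fact that C9 bears the arylated carbon C11 and C8 a methyl group: an aryl alkyne on quaternary C10 and a C8 methyl ketone undergo intramolecular alkyne–carbonyl metathesis, which closes ring B, creates the C8=C9 alkene and places the oxygen on C11 in one operation. The precursor is a cis-2-(arylethynyl)-1-(3-oxobutyl)-2,6,6-trimethylcyclohexane (ring A, C5 and C10 set). The C11 oxygen then drives an alkene transposition that sets C8.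

Key step: step 8

Remark: drimane numbering is used (ring A = C1–C5/C10, ring B = C5–C10, C11 = benzylic carbon) and the α-face is the face of ring B opposite the C10 methyl group; the copper–diphosphine catalyst of step 3 is taken as whichever antipode shows the facial preference needed for the (3R) adduct.

Step 1
Reactants: 1 4,4-dimethylcyclohex-2-en-1-one
Product: 2 2-iodo-4,4-dimethylcyclohex-2-en-1-one
Conditions: I2, pyridine–CH2Cl2, 0 °C → rt
Reagents that add atoms: iodine, II
Why: α-Iodination by a Baylis–Hillman-type addition–elimination sequence (pyridine adds at C3, the enolate is iodinated at C2, pyridine is expelled) is standard for cyclohexenones.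

Step 2
Reactants: 2 2-iodo-4,4-dimethylcyclohex-2-en-1-one; 3 ethynyl(trimethyl)silane
Product: 4 4,4-dimethyl-2-[(trimethylsilyl)ethynyl]cyclohex-2-en-1-one
Conditions: Pd(PPh3)2Cl2 (3 mol %), CuI (6 mol %), i-Pr2NH, THF, 0 °C → rt
Reagents that add atoms: none
Why: Sonogashira coupling, in which the 2-iodoenone is an activated vinyl iodide for oxidative addition to zerovalent palladium and the silyl cap keeps the alkyne protected through the next two steps.

Step 3
Reactants: 4 4,4-dimethyl-2-[(trimethylsilyl)ethynyl]cyclohex-2-en-1-one; 5 2-(2-bromoethyl)-2-methyl-1,3-dioxolane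
Product: 8 (2S,3R)-2,4,4-trimethyl-3-[2-(2-methyl-1,3-dioxolan-2-yl)ethyl]-2-[(trimethylsilyl)ethynyl]cyclohexan-1-one, via Grignard reagent 6 (not isolated), via magnesium enolate 7 (not isolated)
Conditions: 5, Mg, 2-methyltetrahydrofuran, 25 °C; then 4, CuBr·SMe2 (5 mol %), 1-[2-(diphenylphosphanyl)ferrocenyl]ethyl(dicyclohexyl)phosphane (Josiphos, 6 mol %, enantiomer giving the (3R) adduct), t-BuOMe, −78 °C; then MeI, DMPU, −78 → 0 °C
Reagents that add atoms: iodomethane, CI
Why: Copper-catalysed enantioselective conjugate addition of a Grignard reagent followed by C-methylation of the magnesium enolate (three-component coupling), in which the chiral diphosphine–copper complex selects the enone face and sets C3 as R (C5 of the target), and iodomethane enters C2 anti to the new chain, which sits pseudoaxially beside the gem-dimethyl carbon, setting the quaternary centre as 2S (C10) with the alkyne cis to the chain.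

Step 4
Reactants: 8 (2S,3R)-2,4,4-trimethyl-3-[2-(2-methyl-1,3-dioxolan-2-yl)ethyl]-2-[(trimethylsilyl)ethynyl]cyclohexan-1-one
Product: 11 2-methyl-2-{2-[(1R,2S)-2,6,6-trimethyl-2-[(trimethylsilyl)ethynyl]cyclohexyl]ethyl}-1,3-dioxolane, via tosylhydrazone 9 (not isolated), via alkyldiazene 10 (not isolated)
Conditions: TsNHNH2, EtOH, 70 °C; evaporate; catecholborane, CHCl3, 0 °C; then NaOAc·3H2O, 60 °C
Reagents that add atoms: none
Why: Caglioti-type deoxygenation with catecholborane, in which acid-free condensation spares the dioxolane, hydride adds to C=N, acetate induces loss of sulfinate and the alkyldiazene loses dinitrogen to leave CH2, while the silyl alkyne is inert and the adjacent quaternary centre cannot epimerise.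

Step 5
Reactants: 12 methyl 2,4,5-trimethoxybenzoate
Product: 13 methyl 3-iodo-2,4,5-trimethoxybenzoate
Conditions: N-iodosuccinimide, CF3CO2H–MeCN, rt → 50 °C
Reagents that add atoms: N-iodosuccinimide, O=C1CCC(=O)N1I
Why: Electrophilic aromatic iodination should enter at C3, the only free position ortho to two methoxy groups and meta to the ester, whereas C6 is activated by one methoxy group and lies ortho to the ester.

Step 6
Reactants: 11 2-methyl-2-{2-[(1R,2S)-2,6,6-trimethyl-2-[(trimethylsilyl)ethynyl]cyclohexyl]ethyl}-1,3-dioxolane; 13 methyl 3-iodo-2,4,5-trimethoxybenzoate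
Product: 15 methyl 2,4,5-trimethoxy-3-{[(1S,2R)-1,3,3-trimethyl-2-[2-(2-methyl-1,3-dioxolan-2-yl)ethyl]cyclohexyl]ethynyl}benzoate, via ethynyl ketal 14 (not isolated)
Conditions: Pd(PPh3)2Cl2 (5 mol %), CuI (10 mol %), n-Bu4NF, Et3N, THF, 50 °C
Reagents that add atoms: none
Why: One-pot desilylation–Sonogashira coupling, in which fluoride cleaves the C–Si bond and the terminal alkyne, unable to isomerise because its propargylic carbon is quaternary, couples with the aryl iodide while ketal and ester stay untouched.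

Step 7
Reactants: 15 methyl 2,4,5-trimethoxy-3-{[(1S,2R)-1,3,3-trimethyl-2-[2-(2-methyl-1,3-dioxolan-2-yl)ethyl]cyclohexyl]ethynyl}benzoate
Product: 16 methyl 2,4,5-trimethoxy-3-{[(1S,2R)-1,3,3-trimethyl-2-(3-oxobutyl)cyclohexyl]ethynyl}benzoate
Conditions: 1 M aq. HCl (0.2 equiv), THF, rt
Reagents that add atoms: water, O
Why: Acid-catalysed hydrolysis of the dioxolane unmasks the methyl ketone under conditions too mild to hydrate the alkyne or hydrolyse the ester.

Step 8
Reactants: 16 methyl 2,4,5-trimethoxy-3-{[(1S,2R)-1,3,3-trimethyl-2-(3-oxobutyl)cyclohexyl]ethynyl}benzoate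
Product: 18 methyl 2,4,5-trimethoxy-3-{[(4aR,8aS)-2,5,5,8a-tetramethyl-3,4,4a,5,6,7,8,8a-octahydronaphthalen-1-yl]carbonyl}benzoate, via oxetene 17 (not isolated)
Conditions: FeCl3 (anhydrous, 15 mol %), ClCH2CH2Cl, rt → 60 °C
Reagents that add atoms: none
Why: FeCl3 binds the C8 ketone oxygen, alkyne carbon C9 attacks the activated carbonyl carbon, and the vinyl cation developing at C11, stabilised by the di-ortho-methoxy aryl ring, is captured by the same oxygen, so a formal [2+2] cycloaddition gives oxetene 17, whose 4π-electrocyclic ring opening breaks C8–O and leaves the C8=C9 alkene and the C11 ketone. The closest known reaction type is the Lewis- or Brønsted-acid-catalysed intramolecular alkyne–carbonyl metathesis of aryl alkynes tethered to aldehydes or ketones, which gives 1-acylcycloalkenes. Ring B closes in the 6-exo-dig mode (C8–C9 bond formed, C11 exocyclic). No stereocentre is created, and C5 and C10 cannot epimerise (C10 is quaternary, C5 is remote from any carbonyl). The step needs attack through C9 and not C11, which is secured by aryl stabilisation of charge at C11 and by the six- over seven-membered ring, and it needs activation of the ketone and not the much less electrophilic ester; the quaternary propargylic C10 rules out elimination to an allene or enyne.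

Step 9
Reactants: 18 methyl 2,4,5-trimethoxy-3-{[(4aR,8aS)-2,5,5,8a-tetramethyl-3,4,4a,5,6,7,8,8a-octahydronaphthalen-1-yl]carbonyl}benzoate
Product: 19 methyl 3-{(R)-hydroxy[(4aR,8aS)-2,5,5,8a-tetramethyl-3,4,4a,5,6,7,8,8a-octahydronaphthalen-1-yl]methyl}-2,4,5-trimethoxybenzoate
Conditions: 1-methyl-3,3-diphenyltetrahydro-1H,3H-pyrrolo[1,2-c][1,3,2]oxazaborole (0.3 equiv, enantiomer chosen for the C11 configuration of 19), catecholborane, toluene, −40 → 0 °C
Reagents that add atoms: none
Why: Corey–Bakshi–Shibata reduction, in which the carbonyl twisted out of conjugation with the tetrasubstituted alkene is reduced 1,2 and, with the di-ortho-substituted aryl ring taken as the larger substituent, the chosen enantiomer of the oxazaborolidine–borane complex delivers hydride to the Si face of C11 to give the R carbinol, the ester being inert to catecholborane.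

Step 10
Reactants: 19 methyl 3-{(R)-hydroxy[(4aR,8aS)-2,5,5,8a-tetramethyl-3,4,4a,5,6,7,8,8a-octahydronaphthalen-1-yl]methyl}-2,4,5-trimethoxybenzoate
Product: 22 methyl 2,4,5-trimethoxy-3-{(E)-[(2S,4aR,8aS)-2,5,5,8a-tetramethyloctahydronaphthalen-1(2H)-ylidene]methyl}benzoate, via sulfonylhydrazine 20 (not isolated), via allylic diazene 21 (not isolated)
Conditions: 2-nitrobenzenesulfonylhydrazide, PPh3, diethyl azodicarboxylate, N-methylmorpholine, −30 °C → rt
Reagents that add atoms: none
Why: Mitsunobu displacement followed by allylic diazene rearrangement (reductive 1,3-transposition), in which the hydrazide nitrogen displaces the activated C11 oxygen with inversion to give the S sulfonylhydrazine, loss of 2-nitrobenzenesulfinic acid gives the monoalkyl diazene, and dinitrogen is expelled through a suprafacial retro-ene transition state in which C11–H, not the di-ortho-substituted aryl ring, lies beside quaternary C10, so the aryl group ends syn to C8 (E alkene) and hydrogen is delivered to the α-face of C8, giving 8S with the C8 methyl cis to the C10 methyl.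

Step 11
Reactants: 22 methyl 2,4,5-trimethoxy-3-{(E)-[(2S,4aR,8aS)-2,5,5,8a-tetramethyloctahydronaphthalen-1(2H)-ylidene]methyl}benzoate
Product: 23 (2,4,5-trimethoxy-3-{(E)-[(2S,4aR,8aS)-2,5,5,8a-tetramethyloctahydronaphthalen-1(2H)-ylidene]methyl}phenyl)methanol
Conditions: i-Bu2AlH (2.5 equiv), CH2Cl2, −78 → 0 °C; aq. potassium sodium tartrate
Reagents that add atoms: none
Why: Hydride reduction of the methyl ester to the benzylic alcohol, to which the isolated trisubstituted alkene is inert.

Step 12
Reactants: 23 (2,4,5-trimethoxy-3-{(E)-[(2S,4aR,8aS)-2,5,5,8a-tetramethyloctahydronaphthalen-1(2H)-ylidene]methyl}phenyl)methanol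
Product: 24 2,4,5-trimethoxy-3-{(E)-[(2S,4aR,8aS)-2,5,5,8a-tetramethyloctahydronaphthalen-1(2H)-ylidene]methyl}benzaldehyde
Conditions: MnO2 (activated, excess), CH2Cl2, rt
Reagents that add atoms: none
Why: Heterogeneous MnO2 oxidation is selective for benzylic alcohols and stops at the aldehyde without touching the alkene or the allylic C8–H.

Step 13
Reactants: 24 2,4,5-trimethoxy-3-{(E)-[(2S,4aR,8aS)-2,5,5,8a-tetramethyloctahydronaphthalen-1(2H)-ylidene]methyl}benzaldehyde
Product: 25 2,4,5-trihydroxy-3-{(E)-[(2S,4aR,8aS)-2,5,5,8a-tetramethyloctahydronaphthalen-1(2H)-ylidene]methyl}benzaldehyde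
Conditions: BBr3 (6 equiv), CH2Cl2, −78 → 0 °C; then ice-water
Reagents that add atoms: none
Why: Boron tribromide cleaves the three aryl methyl ethers through aryloxyboranes that are hydrolysed on work-up, and low temperature with a prompt quench should keep the trisubstituted alkene and the C8 stereocentre intact.

Compound list
1 | 4,4-dimethylcyclohex-2-en-1-one | CC1(C)CCC(=O)C=C1 | starting material
2 | 2-iodo-4,4-dimethylcyclohex-2-en-1-one | CC1(C)CCC(=O)C(I)=C1 | intermediate
3 | ethynyl(trimethyl)silane | C#C[Si](C)(C)C | starting material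
4 | 4,4-dimethyl-2-[(trimethylsilyl)ethynyl]cyclohex-2-en-1-one | CC1(C)CCC(=O)C(C#C[Si](C)(C)C)=C1 | intermediate
5 | 2-(2-bromoethyl)-2-methyl-1,3-dioxolane | CC1(CCBr)OCCO1 | starting material
6 | bromo[2-(2-methyl-1,3-dioxolan-2-yl)ethyl]magnesium | CC1(CC[Mg]Br)OCCO1 | intermediate (not isolated)
7 | bromomagnesium enolate, bromo{[(3R)-4,4-dimethyl-3-[2-(2-methyl-1,3-dioxolan-2-yl)ethyl]-2-[(trimethylsilyl)ethynyl]cyclohex-1-en-1-yl]oxy}magnesium | CC2(OCCO2)CC[C@@H]1C(C)(C)CCC(O[Mg]Br)=C1C#C[Si](C)(C)C | intermediate (not isolated)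
8 | (2S,3R)-2,4,4-trimethyl-3-[2-(2-methyl-1,3-dioxolan-2-yl)ethyl]-2-[(trimethylsilyl)ethynyl]cyclohexan-1-one | CC2(OCCO2)CC[C@@H]1C(C)(C)CCC(=O)[C@]1(C)C#C[Si](C)(C)C | intermediate
9 | 4-methylbenzenesulfonylhydrazone of 8 (2S,3R) | CC2(OCCO2)CC[C@@H]1C(C)(C)CCC(=NNS(=O)(=O)c3ccc(C)cc3)[C@]1(C)C#C[Si](C)(C)C | intermediate (not isolated)
10 | 2-{2-[(1R,2S)-3-diazenyl-2,6,6-trimethyl-2-[(trimethylsilyl)ethynyl]cyclohexyl]ethyl}-2-methyl-1,3-dioxolane (diazene carbon unassigned) | CC2(OCCO2)CC[C@@H]1C(C)(C)CCC(N=N)[C@]1(C)C#C[Si](C)(C)C | intermediate (not isolated)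
11 | 2-methyl-2-{2-[(1R,2S)-2,6,6-trimethyl-2-[(trimethylsilyl)ethynyl]cyclohexyl]ethyl}-1,3-dioxolane | CC2(OCCO2)CC[C@@H]1C(C)(C)CCC[C@]1(C)C#C[Si](C)(C)C | intermediate
12 | methyl 2,4,5-trimethoxybenzoate | COC(=O)c1cc(OC)c(OC)cc1OC | starting material
13 | methyl 3-iodo-2,4,5-trimethoxybenzoate | COC(=O)c1cc(OC)c(OC)c(I)c1OC | intermediate
14 | 2-{2-[(1R,2S)-2-ethynyl-2,6,6-trimethylcyclohexyl]ethyl}-2-methyl-1,3-dioxolane | CC2(OCCO2)CC[C@@H]1C(C)(C)CCC[C@]1(C)C#C | intermediate (not isolated)
15 | methyl 2,4,5-trimethoxy-3-{[(1S,2R)-1,3,3-trimethyl-2-[2-(2-methyl-1,3-dioxolan-2-yl)ethyl]cyclohexyl]ethynyl}benzoate | CC2(OCCO2)CC[C@@H]1C(C)(C)CCC[C@]1(C)C#Cc1c(OC)c(OC)cc(C(=O)OC)c1OC | intermediate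
16 | methyl 2,4,5-trimethoxy-3-{[(1S,2R)-1,3,3-trimethyl-2-(3-oxobutyl)cyclohexyl]ethynyl}benzoate (key-step precursor) | CC(=O)CC[C@@H]1C(C)(C)CCC[C@]1(C)C#Cc1c(OC)c(OC)cc(C(=O)OC)c1OC | intermediate
17 | oxetene in which oxygen bridges C8 and C11 of the closed decalin (C8–O–C11=C9 ring; C8 unassigned) | CC13OC(c4c(OC)c(OC)cc(C(=O)OC)c4OC)=C1[C@@]2(C)CCCC(C)(C)[C@H]2CC3 | intermediate (not isolated)
18 | methyl 2,4,5-trimethoxy-3-{[(4aR,8aS)-2,5,5,8a-tetramethyl-3,4,4a,5,6,7,8,8a-octahydronaphthalen-1-yl]carbonyl}benzoate (key-step product) | CC1=C(C(=O)c2c(OC)c(OC)cc(C(=O)OC)c2OC)[C@@]2(C)CCCC(C)(C)[C@H]2CC1 | intermediate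
19 | methyl 3-{(R)-hydroxy[(4aR,8aS)-2,5,5,8a-tetramethyl-3,4,4a,5,6,7,8,8a-octahydronaphthalen-1-yl]methyl}-2,4,5-trimethoxybenzoate | CC1=C([C@@H](O)c2c(OC)c(OC)cc(C(=O)OC)c2OC)[C@@]2(C)CCCC(C)(C)[C@H]2CC1 | intermediate
20 | methyl 2,4,5-trimethoxy-3-{(S)-[1-(2-nitrobenzenesulfonyl)hydrazinyl][(4aR,8aS)-2,5,5,8a-tetramethyl-3,4,4a,5,6,7,8,8a-octahydronaphthalen-1-yl]methyl}benzoate | CC1=C([C@H](N(N)S(=O)(=O)c3ccccc3[N+](=O)[O-])c2c(OC)c(OC)cc(C(=O)OC)c2OC)[C@@]2(C)CCCC(C)(C)[C@H]2CC1 | intermediate (not isolated)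
21 | methyl 3-{(S)-diazenyl[(4aR,8aS)-2,5,5,8a-tetramethyl-3,4,4a,5,6,7,8,8a-octahydronaphthalen-1-yl]methyl}-2,4,5-trimethoxybenzoate | CC1=C([C@H](N=N)c2c(OC)c(OC)cc(C(=O)OC)c2OC)[C@@]2(C)CCCC(C)(C)[C@H]2CC1 | intermediate (not isolated)
22 | methyl 2,4,5-trimethoxy-3-{(E)-[(2S,4aR,8aS)-2,5,5,8a-tetramethyloctahydronaphthalen-1(2H)-ylidene]methyl}benzoate | C[C@H]1CC[C@@H]2C(C)(C)CCC[C@]2(C)/C1=C/c1c(OC)c(OC)cc(C(=O)OC)c1OC | intermediate
23 | (2,4,5-trimethoxy-3-{(E)-[(2S,4aR,8aS)-2,5,5,8a-tetramethyloctahydronaphthalen-1(2H)-ylidene]methyl}phenyl)methanol | C[C@H]1CC[C@@H]2C(C)(C)CCC[C@]2(C)/C1=C/c1c(OC)c(OC)cc(CO)c1OC | intermediate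
24 | 2,4,5-trimethoxy-3-{(E)-[(2S,4aR,8aS)-2,5,5,8a-tetramethyloctahydronaphthalen-1(2H)-ylidene]methyl}benzaldehyde | C[C@H]1CC[C@@H]2C(C)(C)CCC[C@]2(C)/C1=C/c1c(OC)c(OC)cc(C=O)c1OC | intermediate
25 | 2,4,5-trihydroxy-3-{(E)-[(2S,4aR,8aS)-2,5,5,8a-tetramethyloctahydronaphthalen-1(2H)-ylidene]methyl}benzaldehyde | C[C@H]1CC[C@@H]2C(C)(C)CCC[C@]2(C)/C1=C/c1c(O)c(O)cc(C=O)c1O | target

Total step count: 13. Longest linear sequence: 12 steps (steps 1–4 and 6–13, from 1); step 5 is a one-step branch.

Steps most likely to fail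

Step 10. The displacement at the crowded C11 centre may be slow, and the benzylic oxyphosphonium may ionise instead, eroding the C11 configuration and with it the control of C8 and of the alkene geometry. The fallback sets out from 19 and returns at 22. The carbinol is converted with ClCO2Me, pyridine and DMAP into the methyl carbonate F6, which is reduced with Pd(OAc)2, n-Bu3P and HCO2H–Et3N in THF at 60 °C (palladium-catalysed formate hydrogenolysis of an allylic carbonate). Zerovalent palladium ionises the carbonate with inversion, and the palladium hydride formed from formate delivers hydrogen to the more substituted allyl terminus C8 on the metal-bearing face. The C11-to-C8 relay is therefore the same, without an SN2 step at carbon.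

Step 3. The copper catalyst may discriminate poorly between the faces of an α-alkynyl enone whose β-carbon adjoins a quaternary centre, or the addition may be slow enough for 1,2-attack to compete. The fallback sets out from 1 and Grignard reagent 6 and returns at 14. The same copper–diphosphine catalyst, as whichever enantiomer delivers the (3S) product, is used on the unsubstituted enone 1, with Me3SiCl trapping, to give the silyl enol ether F1. Treatment with n-Bu4NF and 1-[(trimethylsilyl)ethynyl]-1,2-benziodoxol-3(1H)-one transfers an ethynyl group to C2 and gives the 2-ethynyl ketone F2. KOt-Bu and MeI then methylate the more substituted enolate anti to the C3 chain, giving the 2-ethynyl-2-methyl ketone F3. Its tosylhydrazone F4 is reduced with catecholborane and NaOAc·3H2O to 14, which is coupled with 13 under the conditions of step 6 without fluoride to give 15.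

Step 8. FeCl3 may divert the substrate into alkyne hydration or oxidation of the electron-rich arene before ring closure. The fallback sets out from 16 and returns at 18, forming the same C8–C9 bond in two stages. Hydration with Ph3PAuNTf2 (5 mol %) in dioxane–H2O at 80 °C places oxygen on the benzylic carbon C11 and gives the 1,5-diketone F5. NaOMe in MeOH at 65 °C then effects intramolecular aldol condensation of the C9 enolate onto the C8 ketone; attack of the other enolate on the di-ortho-substituted aryl ketone is sterically disfavoured.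

Further compounds
F1 | step 3 | trimethyl({(3S)-4,4-dimethyl-3-[2-(2-methyl-1,3-dioxolan-2-yl)ethyl]cyclohex-1-en-1-yl}oxy)silane | CC2(OCCO2)CC[C@@H]1C(C)(C)CCC(O[Si](C)(C)C)=C1
F2 | step 3 | (3S)-2-ethynyl-4,4-dimethyl-3-[2-(2-methyl-1,3-dioxolan-2-yl)ethyl]cyclohexan-1-one (C2 unassigned) | CC2(OCCO2)CC[C@@H]1C(C)(C)CCC(=O)C1C#C
F3 | step 3 | (2S,3R)-2-ethynyl-2,4,4-trimethyl-3-[2-(2-methyl-1,3-dioxolan-2-yl)ethyl]cyclohexan-1-one | CC2(OCCO2)CC[C@@H]1C(C)(C)CCC(=O)[C@]1(C)C#C
F4 | step 3 | 4-methylbenzenesulfonylhydrazone of F3 (2S,3R) | CC2(OCCO2)CC[C@@H]1C(C)(C)CCC(=NNS(=O)(=O)c3ccc(C)cc3)[C@]1(C)C#C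
F5 | step 8 | methyl 2,4,5-trimethoxy-3-{[(1R,2R)-1,3,3-trimethyl-2-(3-oxobutyl)cyclohexyl]acetyl}benzoate | CC(=O)CC[C@@H]1C(C)(C)CCC[C@]1(C)CC(=O)c1c(OC)c(OC)cc(C(=O)OC)c1OC
F6 | step 10 | methyl 2,4,5-trimethoxy-3-{(R)-[(methoxycarbonyl)oxy][(4aR,8aS)-2,5,5,8a-tetramethyl-3,4,4a,5,6,7,8,8a-octahydronaphthalen-1-yl]methyl}benzoate | CC1=C([C@@H](OC(=O)OC)c2c(OC)c(OC)cc(C(=O)OC)c2OC)[C@@]2(C)CCCC(C)(C)[C@H]2CC1
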